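The easy step comes first: call r the free monomer charged over the pre-initiator charged; if each pre-initiator begins one chain, the average length in a flask is r times the fraction of the monomer that has gone into chains. That gives r = 40.0 for Thursday's and 10.0 for Friday's. The objection cannot be computed away, because the earlier runs show no chain count, so this stays a guess.

in all of them: free monomer 20 mM
- autumn: pre-initiator 0.53 mM; run made earlier
- noon: pre-initiator 0.99 mM; run made earlier
- spring: pre-initiator 1.9 mM; run made earlier
- Thursday's: pre-initiator 0.50 mM; time 3.0 h
- Friday's: pre-initiator 2.0 mM; time 3.0 h

| run | time / min | monomer in chains / % | free monomer / % |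
|---|---|---|---|
| autumn | 20.0 | 9.0 | 89.5 |
| autumn | 40.0 | 24.4 | 74.2 |
| autumn | 50.0 | 33.7 | 66.3 |
| autumn | 80.0 | 48.2 | 48.5 |
| autumn | 90.0 | 53.6 | 44.7 |
| noon | 8.00 | 3.2 | 97.4 |
| noon | 15.0 | 10.7 | 88.6 |
| noon | 25.0 | 24.6 | 76.3 |
| noon | 50.0 | 52.9 | 44.7 |
| noon | 90.0 | 75.8 | 21.9 |
| spring | 8.00 | 5.6 | 92.2 |
| spring | 25.0 | 40.0 | 57.0 |
| spring | 40.0 | 67.1 | 35.1 |
| spring | 60.0 | 85.5 | 17.4 |
| spring | 90.0 | 94.0 | 6.7 |

(each reading ± 1 percentage point)

* which of the two ends with the longer chains by the average number of monomer units in a chain (chains begun, living or dead) ("neither" if they lie within 10%) (Thursday's / Friday's / neither)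
* average number of monomer units in a chain (chains begun, living or dead) at the end, Thursday's
* average number of monomer units in a chain (chains begun, living or dead) at the end, Friday's

- the average divides the monomer in chains by the number of chains begun, living and dead together
- the numbers in the tables scatter by 1 percentage point (one standard deviation)
- the earlier runs do not show the number of chains; that part of a forecast is a guess

What remains is the fraction. Free monomer falls pseudo-first-order, so ln(charged/left) is the time integral of a rate that follows the active ends, and these should scale with the pre-initiator. I therefore define the dose g, ln(charged/left) per mM of pre-initiator at 90.0 min. The autumn, noon and spring runs give 1.52 /mM, 1.53 /mM and 1.42 /mM. Spring is lower, but its free monomer reading is the smallest, so the scatter weighs most there. I take the mean, 1.49 /mM.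

The asked time is 3.0 h, later than every reading. If the dose stopped at its 90.0 min value, Thursday's would end at 21.0; if it doubled, at 31.0. Doubling assumes that the mean slope of the first 90.0 min goes on, yet noon's slope, as read off its scattered readings, drops from 0.0214 /min to 0.0178 /min. That drop is small, but it counts against a straight line, so I commit to the midpoint, 26.0. The same two assumptions put Friday's at 9.49 and 9.97, so I expect Thursday's to be longer.

The forecast differs from me on Thursday's. It says Thursday's, with 32 for Thursday's and 10 for Friday's, on the ground that “Late slopes sag only slightly, so there is little loss of active centres.”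

The flasks give Thursday's, with 25.7 for Thursday's and 10.5 for Friday's.

    free monomer + initiator → living end + monomer in chains (k = 42.0 /M/min)
    free monomer + living end → monomer in chains + living end, rate k2*[living end]*[free monomer] (k = 62.0 /M/min)
    living end → dead end (k = 0.0290 /min)
    pre-initiator → initiator (k = 0.0220 /min)
    monomer in chains → over-reaction product (k = 1.80 × 10⁻⁴ /min)

Thursday's holds 63.1% monomer in chains and 35.6% free monomer at 3.0 h, where the forecast reckoned about 80% conversion. At 1.50 h, g leaves 47.4% free monomer in Thursday's, and the flask has 48.7%; in Friday's it leaves 5.06%, and the flask has 5.41%. Over that first stretch, g gives Thursday's free monomer a mean half-life of 83.6 min. At 3.00 h, the half-life of Thursday's free monomer by the chain growth step is 8.3 h, longer by a factor of 5.96.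

The data are calculated for an exercise, noise included.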